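**Strategy.** The plan rests on cutting the C5–C6 bond of ring B, whose two carbons carry the cis oxygen pair (C5 ester, C6 hydroxyl) of the target. A samarium diiodide pinacol cyclisation of a dialdehyde forms this bond, closes ring B as a trans-fused chair and sets both carbinol centres at once, C5–O equatorial and C6–O axial. The precursor is a ring A cyclohexene with the quaternary C1, an axial silyl ether at C4, a formyl group on C4a and a 4-oxobut-1-en-2-yl arm on C8a, made from a Birch-derived dienone by asymmetric conjugate addition. The C4 oxygen later passes its configuration to C2 by an Ireland–Claisen rearrangement.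

Key step: step 14

Remark: the decalin locants C1–C8a of the target are used for every intermediate, including the monocyclic ones; β is the face of H-8a and of the C1 carbon substituent C9, α the face of H-4a and of the C1 methyl.

Step 1
Reactants: 1 benzoic acid; 2 iodomethane
Product: 4 1-methylcyclohexa-2,5-diene-1-carboxylic acid, via Birch enediolate 3 (not isolated)
Conditions: Li, NH3(l)/THF, −78 °C; then MeI, −78 °C → rt; aq. HCl
Reagents that add atoms: none
Why: Birch reduction of the benzoate gives the cross-conjugated enediolate, which iodomethane alkylates at the carboxyl-bearing carbon (Birch reductive alkylation), so the future C1 with its methyl and C9 is made as a prochiral quaternary carbon.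

Step 2
Reactants: 4 1-methylcyclohexa-2,5-diene-1-carboxylic acid
Product: 5 (1-methylcyclohexa-2,5-dien-1-yl)methanol
Conditions: LiAlH4, THF, 0 °C → reflux
Reagents that add atoms: none
Why: Hydride reduction of the carboxylic acid gives the neopentyl alcohol and leaves the skipped diene untouched.

Step 3
Reactants: 5 (1-methylcyclohexa-2,5-dien-1-yl)methanol
Product: 6 tert-butyl[(1-methylcyclohexa-2,5-dien-1-yl)methoxy]diphenylsilane
Conditions: TBDPSCl, imidazole, DMF, rt
Reagents that add atoms: tert-butyl(chloro)diphenylsilane, CC(C)(C)[Si](Cl)(c1ccccc1)c1ccccc1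
Why: Standard silylation; the acid-stable TBDPS ether should last until step 22 and makes the oxymethyl group clearly larger than the methyl group for step 7.

Step 4
Reactants: 6 TBDPS ether of the dienyl methanol
Product: 7 4-[(tert-butyldiphenylsilyl)oxymethyl]-4-methylcyclohexa-2,5-dien-1-one
Conditions: PDC, t-BuOOH, Celite, PhH, rt
Reagents that add atoms: tert-butyl hydroperoxide, CC(C)(C)OO
Why: Chromium/hydroperoxide oxidation of the doubly allylic CH2 of a 3,3-disubstituted cyclohexa-1,4-diene gives the cross-conjugated dienone (bis-allylic oxidation).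

Step 5
Reactants: 8 but-3-yn-1-ol
Product: 9 (but-3-yn-1-yloxy)triethylsilane
Conditions: TESCl, imidazole, CH2Cl2, 0 °C
Reagents that add atoms: chlorotriethylsilane, CC[Si](Cl)(CC)CC
Why: Silylation masks the future C6 oxygen as a primary TES ether that can later be removed in the presence of TBS and TBDPS ethers.

Step 6
Reactants: 9 (but-3-yn-1-yloxy)triethylsilane
Product: 11 4,4,5,5-tetramethyl-2-[4-(triethylsilyloxy)but-1-en-2-yl]-1,3,2-dioxaborolane, via alkenylalane 10 (not isolated)
Conditions: Ni(dppp)Cl2 (3 mol %), DIBAL-H, THF, 0 °C → rt; then MeOBpin, 0 °C → rt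
Reagents that add atoms: 2-methoxy-4,4,5,5-tetramethyl-1,3,2-dioxaborolane, COB1OC(C)(C)C(C)(C)O1
Why: Nickel-catalysed hydroalumination with the dppp ligand places aluminium on the internal alkyne carbon, and exchange with the methoxyboronate gives the 1,1-disubstituted alkenyl boronate (future C8 with its methylene, C7 and C6).

Step 7
Reactants: 7 4,4-disubstituted cyclohexadienone; 11 2-alkenyl pinacol boronate
Product: 12 C8a-alkenyl enone (C4 ketone; C2=C3; arm α at C8a)
Conditions: [RhCl(C2H4)2]2 (2.5 mol %), (R)-BINAP (6 mol %), aq. KOH (0.3 equiv), dioxane/H2O 10:1, 40 °C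
Reagents that add atoms: none
Why: Rhodium-catalysed asymmetric conjugate addition of the alkenyl boronate (Hayashi–Miyaura reaction) desymmetrises the dienone: the ligand (sense assigned by analogy with cyclohex-2-enone) selects the enantioface and the larger silyloxymethyl group directs attack anti to itself, so the arm should enter on the α face of C8a, cis to the C1 methyl, which sets C8a and makes C1 stereogenic.

Step 8
Reactants: 12 C8a-alkenyl enone
Product: 15 C4a-(triethylsilyloxymethyl) enone (CH2OTES β; trans to the C8a arm), via lithium dienolate 13 (not isolated), via lithium aldolate 14 (not isolated)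
Conditions: LDA, THF, −78 °C; CH2O (g), −78 °C; then TESCl, −78 → 0 °C
Reagents that add atoms: formaldehyde, C=O; chlorotriethylsilane, CC[Si](Cl)(CC)CC
Why: Kinetic α′-deprotonation (C1 carries no γ-hydrogen) and aldol addition to monomeric formaldehyde anti to the neighbouring C8a arm set C4a trans to C8a, and silylating the aldolate in the flask prevents retro-aldol and dehydration.

Step 9
Reactants: 15 C4a-(triethylsilyloxymethyl) enone
Product: 16 4α-allylic alcohol (pseudoequatorial OH)
Conditions: NaBH4, CeCl3·7H2O, MeOH/THF, −78 °C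
Reagents that add atoms: none
Why: Luche reduction is 1,2-selective, and axial hydride delivery on the β face of the anchored half-chair should give the pseudoequatorial 4α-alcohol (cis to the C8a arm), which is the epimer to be inverted.

Step 10
Reactants: 16 4α-allylic alcohol
Product: 17 4β-chloroacetate
Conditions: ClCH2CO2H, PPh3, DIAD, PhMe, 0 °C → rt
Reagents that add atoms: chloroacetic acid, OC(=O)CCl
Why: Mitsunobu esterification inverts C4 by SN2 displacement to the axial 4β-oxygen, cis to the C4a substituent, and the SN2′ path is blocked because C2 is neopentyl.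

Step 11
Reactants: 17 4β-chloroacetate
Product: 18 4β-allylic alcohol
Conditions: K2CO3 (cat.), MeOH, 0 °C
Reagents that add atoms: none
Why: The activated chloroacetate undergoes transesterification within minutes, much faster than primary TES ethers are cleaved.

Step 12
Reactants: 18 4β-allylic alcohol
Product: 20 4β-OTBS diol (free C5–OH and C6–OH), via tris-silyl ether 19 (not isolated)
Conditions: TBSOTf, 2,6-lutidine, CH2Cl2, −78 → 0 °C; then MeOH, PPTS, 0 °C → rt
Reagents that add atoms: tert-butyldimethylsilyl trifluoromethanesulfonate, CC(C)(C)[Si](C)(C)OS(=O)(=O)C(F)(F)F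
Why: The silyl triflate protects the hindered axial 4β-hydroxyl, and mild acid methanolysis then removes only the two primary TES ethers (primary TES is far more labile than secondary TBS or TBDPS).

Step 13
Reactants: 20 4β-OTBS diol
Product: 21 dialdehyde (C4a formyl; C8a 4-oxobut-1-en-2-yl arm; 4β-OTBS)
Conditions: Dess–Martin periodinane, NaHCO3, CH2Cl2, 0 °C → rt; filtered and used at once
Reagents that add atoms: none
Why: Buffered hypervalent-iodine oxidation converts both primary alcohols to aldehydes without amine base, which should avoid migration of the 8-methylene into conjugation with the C6 aldehyde and epimerisation at C4a.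

Step 14
Reactants: 21 dialdehyde
Product: 22 trans-decalin cis-5,6-diol (5α-OH equatorial; 6α-OH axial; 8-methylene; 4β-OTBS)
Conditions: SmI2 (3 equiv), t-BuOH (3 equiv), THF, −78 → −20 °C; aq. NH4Cl
Reagents that add atoms: none
Why: Single-electron transfer from SmI2 to one aldehyde gives a samarium ketyl whose carbon adds to the second, Sm(III)-bound aldehyde (6-exo-trig attack on the carbonyl carbon, closing ring B through the new C5–C6 bond); a second electron and protonation by t-BuOH give the diol. The closest known reaction type is the SmI2 pinacol cyclisation of 1,6-dialdehydes to cis-cyclohexane-1,2-diols. Because the C4a and C8a bonds are both equatorial on ring A, ring B forms as a trans-fused chair. C5 is controlled by the axial 4β-silyloxy group: an axial C5–O would be syn-diaxial to it, so C5–O sits equatorial (α); C6 is controlled by the samarium bridge between the two oxygens, which holds them cis and therefore puts C6–O axial (α). The step needs carbonyl–carbonyl coupling to outrun enolisation (migration of the 8-methylene into conjugation with the C6 aldehyde, epimerisation or β-elimination at C4a); the neutral medium at −78 °C, the sp3 silyl-protected C4 and the poor leaving-group ability of silyloxide should secure this.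

Step 15
Reactants: 22 trans-decalin cis-5,6-diol
Product: 23 8β-methyl diol
Conditions: [Ir(cod)(PCy3)(py)]PF6 (5 mol %), H2 (1 atm), CH2Cl2, 0 °C → rt
Reagents that add atoms: none
Why: Hydroxyl-directed hydrogenation: iridium bound to the axial 6α-hydroxyl should deliver hydrogen to the α face of the 8-methylene, giving the equatorial 8β-methyl, while the C2=C3 alkene, shielded by C1 and the 4-silyloxy group, should stay.

Step 16
Reactants: 23 8β-methyl diol
Product: 25 5,6-acetonide with free 4β-OH, via triol 24 (not isolated)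
Conditions: CSA, MeOH/CH2Cl2, rt; concentrate; then 2,2-dimethoxypropane, acetone, rt
Reagents that add atoms: 2,2-dimethoxypropane, COC(C)(C)OC
Why: Acid methanolysis removes the secondary TBS ether but not the acid-stable primary TBDPS ether, and acetal exchange then protects the cis-5,6-diol as the five-membered acetonide (the axial O4 and equatorial O5 cannot span a chair dioxane).

Step 17
Reactants: 25 5,6-acetonide with free 4β-OH
Product: 26 4β-propanoate
Conditions: (EtCO)2O, Et3N, DMAP, CH2Cl2, rt
Reagents that add atoms: propanoic anhydride, CCC(=O)OC(=O)CC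
Why: DMAP-catalysed acylation of the axial allylic alcohol installs the three-carbon unit that becomes C1′, its methyl and the ethyl CH2 of the sec-butyl group.

Step 18
Reactants: 26 4β-propanoate
Product: 29 (S)-2-(decalin-2β-yl)propanoic acid (C3=C4 alkene), via silyl ketene acetal 27 (not isolated), via trimethylsilyl ester 28 (not isolated)
Conditions: LDA, THF/DMPU 3:1, −78 °C; TMSCl/Et3N, −78 °C → rt, then 65 °C; aq. NH4Cl
Reagents that add atoms: none
Why: Ireland–Claisen rearrangement: the Z(O)-enolate gives the (Z)-silyl ketene acetal, whose suprafacial [3,3] shift on the β face turns C4–O(β) into the C2–C(β) bond and, through the boat transition state that keeps OSi and the α-methyl away from ring A and the quaternary C1, sets the side-chain carbon so that its carboxyl carbon becomes the ethyl CH2 of the (R)-sec-butyl group (a butanoate would put the ethyl group where the methyl must be).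

Step 19
Reactants: 29 side-chain carboxylic acid
Product: 30 side-chain primary alcohol
Conditions: LiAlH4, THF, 0 °C → rt
Reagents that add atoms: none
Why: Hydride reduction of the acid to the primary alcohol leaves the acetonide, silyl ether and alkene intact.

Step 20
Reactants: 30 side-chain primary alcohol
Product: 31 side-chain tosylate
Conditions: TsCl, Et3N, DMAP (cat.), CH2Cl2, 0 °C → rt
Reagents that add atoms: 4-methylbenzenesulfonyl chloride, Cc1ccc(cc1)S(Cl)(=O)=O
Why: Sulfonylation activates the primary carbinol for carbon–carbon bond formation.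

Step 21
Reactants: 31 side-chain tosylate
Product: 32 2β-[(R)-butan-2-yl] silyl ether
Conditions: Me2CuLi (from CuI, MeLi), Et2O, −20 → 0 °C
Reagents that add atoms: methyllithium (as lithium dimethylcuprate), [Li]C
Why: SN2 displacement of the primary tosylate by the methyl cuprate completes the sec-butyl group without touching its stereocentre.

Step 22
Reactants: 32 2β-[(R)-butan-2-yl] silyl ether
Product: 33 C9 primary alcohol
Conditions: TBAF, THF, rt → 45 °C
Reagents that add atoms: none
Why: Fluoride cleaves the neopentyl TBDPS ether, and the acetonide is inert to it.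

Step 23
Reactants: 33 C9 primary alcohol
Product: 34 C9 aldehyde
Conditions: Dess–Martin periodinane, NaHCO3, CH2Cl2, rt
Reagents that add atoms: none
Why: Mild oxidation gives the neopentyl aldehyde, which cannot enolise.

Step 24
Reactants: 34 C9 aldehyde
Product: 35 C9 allylic alcohols (both epimers)
Conditions: CH2=CHMgBr, THF, −78 → 0 °C
Reagents that add atoms: vinylmagnesium bromide, C=C[Mg]Br
Why: Grignard addition to the hindered, non-enolisable aldehyde adds C10 and C11; the new carbinol centre is removed in step 25, so both epimers are carried on.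

Step 25
Reactants: 35 C9 allylic alcohols
Product: 36 C9 vinyl ketone
Conditions: Dess–Martin periodinane, NaHCO3, CH2Cl2, rt
Reagents that add atoms: none
Why: Oxidation of the allylic alcohol gives the enone, which cannot enolise towards the quaternary C1.

Step 26
Reactants: 36 C9 vinyl ketone
Product: 37 11-O-PMB β-alkoxy ketone
Conditions: 4-MeOC6H4CH2OH (3 equiv), PMe3 (10 mol %), MeCN, rt
Reagents that add atoms: (4-methoxyphenyl)methanol, COc1ccc(CO)cc1
Why: Phosphine-catalysed oxa-Michael addition of the alcohol to the unhindered terminal carbon gives the 3-oxypropanoyl chain with its oxygen already protected.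

Step 27
Reactants: 37 11-O-PMB β-alkoxy ketone
Product: 38 5α,6α-diol (11-O-PMB)
Conditions: AcOH/H2O/THF 3:1:1, 45 °C
Reagents that add atoms: none
Why: Aqueous acetic acid hydrolyses the acetonide; the PMB ether and the β-alkoxy ketone tolerate it.

Step 28
Reactants: 39 tert-butyl 3-oxobutanoate
Product: 40 tert-butyl (E)-3-(trifluoromethylsulfonyloxy)but-2-enoate
Conditions: Tf2O, aq. Me4NOH, PhMe, 5 °C
Reagents that add atoms: trifluoromethanesulfonic anhydride, O=S(=O)(OS(=O)(=O)C(F)(F)F)C(F)(F)F
Why: O-sulfonylation of the non-chelated ammonium enolate should give the E enol triflate (ester trans to OTf), which fixes the later alkene geometry.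

Step 29
Reactants: 40 (E)-enol triflate; 41 methyl bromoacetate
Product: 43 1-tert-butyl 5-methyl (E)-3-methylpent-2-enedioate, via Reformatsky reagent 42 (not isolated)
Conditions: Zn, TMSCl (cat.), THF; then 40, Pd2(dba)3 (2.5 mol %), XPhos (6 mol %), THF, 50 °C
Reagents that add atoms: none
Why: Negishi cross-coupling of the zinc ester enolate with the enol triflate proceeds with retention of the alkene geometry and gives the diester with two distinguishable ester groups.

Step 30
Reactants: 43 mixed diester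
Product: 44 (E)-5-methoxy-3-methyl-5-oxopent-2-enoic acid
Conditions: TFA/CH2Cl2 1:4, 0 °C → rt
Reagents that add atoms: none
Why: Acidolysis removes only the tert-butyl ester, so the conjugated carboxyl is freed while the methyl ester and the E alkene stay.

Step 31
Reactants: 38 5α,6α-diol (11-O-PMB); 44 half-ester acid
Product: 47 C5 ester with free 6α-OH (11-O-PMB), via acid chloride 45 (not isolated), via stannylene acetal 46 (not isolated)
Conditions: 44, 1-chloro-N,N,2-trimethylprop-1-en-1-amine, CH2Cl2, 0 °C; 38, Bu2SnO, PhMe, reflux (−H2O); then combine, 0 °C → rt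
Reagents that add atoms: none
Why: Stannylene-mediated monoacylation of a cis-diol reacts at the equatorial oxygen (O5), and using a base-free acid chloride avoids the vinylketene pathway that would scramble the E alkene.

Step 32
Reactants: 47 C5 ester with free 6α-OH (11-O-PMB)
Product: 48 tandyukisin B
Conditions: DDQ, CH2Cl2/pH 7 buffer 10:1, 0 °C → rt
Reagents that add atoms: none
Why: Oxidative cleavage of the PMB ether under buffered conditions frees the primary hydroxyl without base, so the β-hydroxy ketone and both esters should survive.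

Compound list
1 | benzoic acid | OC(=O)c1ccccc1 | starting material
2 | iodomethane | CI | starting material
3 | dilithium (cyclohexa-2,5-dien-1-ylidene)methanediolate (Birch enediolate) | [Li+].[Li+].[O-]C([O-])=C1C=CCC=C1 | intermediate
4 | 1-methylcyclohexa-2,5-diene-1-carboxylic acid | CC1(C(O)=O)C=CCC=C1 | intermediate
5 | (1-methylcyclohexa-2,5-dien-1-yl)methanol | CC1(CO)C=CCC=C1 | intermediate
6 | tert-butyl[(1-methylcyclohexa-2,5-dien-1-yl)methoxy]diphenylsilane | CC1(CO[Si](c2ccccc2)(c2ccccc2)C(C)(C)C)C=CCC=C1 | intermediate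
7 | 4-[(tert-butyldiphenylsilyl)oxymethyl]-4-methylcyclohexa-2,5-dien-1-one | CC1(CO[Si](c2ccccc2)(c2ccccc2)C(C)(C)C)C=CC(=O)C=C1 | intermediate
8 | but-3-yn-1-ol | C#CCCO | starting material
9 | (but-3-yn-1-yloxy)triethylsilane | C#CCCO[Si](CC)(CC)CC | intermediate
10 | diisobutyl[4-(triethylsilyloxy)but-1-en-2-yl]alane | C=C(CCO[Si](CC)(CC)CC)[Al](CC(C)C)CC(C)C | intermediate
11 | 4,4,5,5-tetramethyl-2-[4-(triethylsilyloxy)but-1-en-2-yl]-1,3,2-dioxaborolane | C=C(CCO[Si](CC)(CC)CC)B1OC(C)(C)C(C)(C)O1 | intermediate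
12 | enone: C4 ketone, C2=C3; C1 α-CH3 and β-CH2OTBDPS; C8a α-[4-(triethylsilyloxy)but-1-en-2-yl] (H-8a β) | CC[Si](CC)(CC)OCCC(=C)[C@H]1CC(=O)C=C[C@]1(C)CO[Si](c2ccccc2)(c2ccccc2)C(C)(C)C | intermediate
13 | lithium dienolate of 12 (C4–O−, C4=C4a, C2=C3) | [Li+].CC[Si](CC)(CC)OCCC(=C)[C@H]1C=C([O-])C=C[C@]1(C)CO[Si](c2ccccc2)(c2ccccc2)C(C)(C)C | intermediate
14 | lithium aldolate: 12 with β-CH2O− on C4a (H-4a α) | [Li+].CC[Si](CC)(CC)OCCC(=C)[C@H]1[C@H](C[O-])C(=O)C=C[C@]1(C)CO[Si](c2ccccc2)(c2ccccc2)C(C)(C)C | intermediate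
15 | enone 12 with β-CH2OTES on C4a (H-4a α; trans to the C8a arm) | CC[Si](CC)(CC)OCCC(=C)[C@H]1[C@H](CO[Si](CC)(CC)CC)C(=O)C=C[C@]1(C)CO[Si](c2ccccc2)(c2ccccc2)C(C)(C)C | intermediate
16 | 4α-alcohol of 15 (OH trans to the C4a substituent) | CC[Si](CC)(CC)OCCC(=C)[C@H]1[C@H](CO[Si](CC)(CC)CC)[C@@H](O)C=C[C@]1(C)CO[Si](c2ccccc2)(c2ccccc2)C(C)(C)C | intermediate
17 | 4β-chloroacetate (ester cis to the C4a substituent) | CC[Si](CC)(CC)OCCC(=C)[C@H]1[C@H](CO[Si](CC)(CC)CC)[C@H](OC(=O)CCl)C=C[C@]1(C)CO[Si](c2ccccc2)(c2ccccc2)C(C)(C)C | intermediate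
18 | 4β-alcohol | CC[Si](CC)(CC)OCCC(=C)[C@H]1[C@H](CO[Si](CC)(CC)CC)[C@H](O)C=C[C@]1(C)CO[Si](c2ccccc2)(c2ccccc2)C(C)(C)C | intermediate
19 | 4β-OTBS ether carrying both primary TES ethers | CC[Si](CC)(CC)OCCC(=C)[C@H]1[C@H](CO[Si](CC)(CC)CC)[C@H](O[Si](C)(C)C(C)(C)C)C=C[C@]1(C)CO[Si](c2ccccc2)(c2ccccc2)C(C)(C)C | intermediate
20 | diol: 4β-OTBS; C4a β-CH2OH; C8a α-(4-hydroxybut-1-en-2-yl); C1 α-CH3, β-CH2OTBDPS; C2=C3 | OCCC(=C)[C@H]1[C@H](CO)[C@H](O[Si](C)(C)C(C)(C)C)C=C[C@]1(C)CO[Si](c2ccccc2)(c2ccccc2)C(C)(C)C | intermediate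
21 | dialdehyde: 4β-OTBS; C4a β-CHO; C8a α-(4-oxobut-1-en-2-yl); C1 α-CH3, β-CH2OTBDPS; C2=C3 | O=CCC(=C)[C@H]1[C@H](C=O)[C@H](O[Si](C)(C)C(C)(C)C)C=C[C@]1(C)CO[Si](c2ccccc2)(c2ccccc2)C(C)(C)C | intermediate
22 | trans-decalin (H-4a α, H-8a β): 5α-OH (equatorial), 6α-OH (axial), 8-methylene, 4β-OTBS, C2=C3, C1 α-CH3 and β-CH2OTBDPS | C=C1C[C@@H](O)[C@@H](O)[C@@H]2[C@H](O[Si](C)(C)C(C)(C)C)C=C[C@](C)(CO[Si](c3ccccc3)(c3ccccc3)C(C)(C)C)[C@@H]12 | intermediate
23 | 8β-methyl analogue of 22 (methyl equatorial, H-8 α) | C[C@@H]1C[C@@H](O)[C@@H](O)[C@@H]2[C@H](O[Si](C)(C)C(C)(C)C)C=C[C@](C)(CO[Si](c3ccccc3)(c3ccccc3)C(C)(C)C)[C@@H]12 | intermediate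
24 | 4β,5α,6α-triol | C[C@@H]1C[C@@H](O)[C@@H](O)[C@@H]2[C@H](O)C=C[C@](C)(CO[Si](c3ccccc3)(c3ccccc3)C(C)(C)C)[C@@H]12 | intermediate
25 | 5α,6α-O-isopropylidene acetal with free 4β-OH | C[C@@H]1C[C@@H](OC2(C)C)[C@@H](O2)[C@@H]3[C@H](O)C=C[C@](C)(CO[Si](c4ccccc4)(c4ccccc4)C(C)(C)C)[C@@H]13 | intermediate
26 | 4β-propanoate of 25 | C[C@@H]1C[C@@H](OC2(C)C)[C@@H](O2)[C@@H]3[C@H](OC(=O)CC)C=C[C@](C)(CO[Si](c4ccccc4)(c4ccccc4)C(C)(C)C)[C@@H]13 | intermediate
27 | (Z)-O-trimethylsilyl ketene acetal of 26 (methyl cis to OSi) | C[C@@H]1C[C@@H](OC2(C)C)[C@@H](O2)[C@@H]3[C@H](O/C(O[Si](C)(C)C)=C/C)C=C[C@](C)(CO[Si](c4ccccc4)(c4ccccc4)C(C)(C)C)[C@@H]13 | intermediate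
28 | trimethylsilyl (S)-2-(decalin-2β-yl)propanoate (C3=C4; acetonide; CH2OTBDPS) | C[Si](C)(C)OC(=O)[C@@H](C)[C@H]1C=C[C@H]2[C@H](OC3(C)C)[C@H](O3)C[C@@H](C)[C@@H]2[C@@]1(C)CO[Si](c4ccccc4)(c4ccccc4)C(C)(C)C | intermediate
29 | (S)-2-(decalin-2β-yl)propanoic acid | OC(=O)[C@@H](C)[C@H]1C=C[C@H]2[C@H](OC3(C)C)[C@H](O3)C[C@@H](C)[C@@H]2[C@@]1(C)CO[Si](c4ccccc4)(c4ccccc4)C(C)(C)C | intermediate
30 | (S)-2-(decalin-2β-yl)propan-1-ol | OC[C@@H](C)[C@H]1C=C[C@H]2[C@H](OC3(C)C)[C@H](O3)C[C@@H](C)[C@@H]2[C@@]1(C)CO[Si](c4ccccc4)(c4ccccc4)C(C)(C)C | intermediate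
31 | 4-methylbenzenesulfonate of 30 | Cc1ccc(cc1)S(=O)(=O)OC[C@@H](C)[C@H]1C=C[C@H]2[C@H](OC3(C)C)[C@H](O3)C[C@@H](C)[C@@H]2[C@@]1(C)CO[Si](c4ccccc4)(c4ccccc4)C(C)(C)C | intermediate
32 | 2β-[(R)-butan-2-yl] decalin: C3=C4; 5,6-acetonide; 8β-CH3; C1 α-CH3 and β-CH2OTBDPS | CC[C@@H](C)[C@H]1C=C[C@H]2[C@H](OC3(C)C)[C@H](O3)C[C@@H](C)[C@@H]2[C@@]1(C)CO[Si](c4ccccc4)(c4ccccc4)C(C)(C)C | intermediate
33 | C9 primary alcohol (C1 β-CH2OH) | CC[C@@H](C)[C@H]1C=C[C@H]2[C@H](OC3(C)C)[C@H](O3)C[C@@H](C)[C@@H]2[C@@]1(C)CO | intermediate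
34 | C9 aldehyde (C1 β-CHO) | CC[C@@H](C)[C@H]1C=C[C@H]2[C@H](OC3(C)C)[C@H](O3)C[C@@H](C)[C@@H]2[C@@]1(C)C=O | intermediate
35 | C9 allylic alcohols (1-hydroxyprop-2-enyl on C1; both C9 epimers) | CC[C@@H](C)[C@H]1C=C[C@H]2[C@H](OC3(C)C)[C@H](O3)C[C@@H](C)[C@@H]2[C@@]1(C)C(O)C=C | intermediate
36 | C9 vinyl ketone (prop-2-enoyl on C1) | CC[C@@H](C)[C@H]1C=C[C@H]2[C@H](OC3(C)C)[C@H](O3)C[C@@H](C)[C@@H]2[C@@]1(C)C(=O)C=C | intermediate
37 | 3-(4-methoxybenzyloxy)propanoyl ketone (acetonide) | CC[C@@H](C)[C@H]1C=C[C@H]2[C@H](OC3(C)C)[C@H](O3)C[C@@H](C)[C@@H]2[C@@]1(C)C(=O)CCOCc1ccc(OC)cc1 | intermediate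
38 | 5α,6α-diol of 37 | CC[C@@H](C)[C@H]1C=C[C@H]2[C@H](O)[C@H](O)C[C@@H](C)[C@@H]2[C@@]1(C)C(=O)CCOCc1ccc(OC)cc1 | intermediate
39 | tert-butyl 3-oxobutanoate | CC(=O)CC(=O)OC(C)(C)C | starting material
40 | tert-butyl (E)-3-(trifluoromethylsulfonyloxy)but-2-enoate | C/C(OS(=O)(=O)C(F)(F)F)=C\C(=O)OC(C)(C)C | intermediate
41 | methyl bromoacetate | COC(=O)CBr | starting material
42 | bromo(2-methoxy-2-oxoethyl)zinc | COC(=O)C[Zn]Br | intermediate
43 | 1-tert-butyl 5-methyl (E)-3-methylpent-2-enedioate | COC(=O)C/C(C)=C/C(=O)OC(C)(C)C | intermediate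
44 | (E)-5-methoxy-3-methyl-5-oxopent-2-enoic acid | COC(=O)C/C(C)=C/C(O)=O | intermediate
45 | methyl (E)-5-chloro-3-methyl-5-oxopent-3-enoate | COC(=O)C/C(C)=C/C(Cl)=O | intermediate
46 | 5,6-O-dibutylstannylene acetal of 38 | CC[C@@H](C)[C@H]1C=C[C@H]2[C@H](O[Sn]3(CCCC)CCCC)[C@H](O3)C[C@@H](C)[C@@H]2[C@@]1(C)C(=O)CCOCc1ccc(OC)cc1 | intermediate
47 | 5-O-[(E)-5-methoxy-3-methyl-5-oxopent-2-enoyl] ester with free 6α-OH and 11-O-PMB | CC[C@@H](C)[C@H]1C=C[C@H]2[C@H](OC(=O)/C=C(\C)CC(=O)OC)[C@H](O)C[C@@H](C)[C@@H]2[C@@]1(C)C(=O)CCOCc1ccc(OC)cc1 | intermediate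
48 | tandyukisin B | CC[C@@H](C)[C@H]1C=C[C@H]2[C@H](OC(=O)/C=C(\C)CC(=O)OC)[C@H](O)C[C@@H](C)[C@@H]2[C@@]1(C)C(=O)CCO | target

Total step count: 32. Longest linear sequence: 27 steps (steps 1–4, 7–27, 31 and 32).

Steps most likely to fail

Step 14 (key step). The process at risk is enolisation before or during electron transfer, which would move the 8-methylene into conjugation with the C6 aldehyde, together with loss of the cis/equatorial preference of the samarium-bridged chair. The fallback sets out from diol 20 and fixes C8 before ring closure. Iridium-catalysed asymmetric hydrogenation of the 1,1-disubstituted alkene with a chiral P,N-ligand catalyst, the ligand enantiomer being chosen for the 8-methyl configuration of the target, would give the saturated diol F1. Buffered Dess–Martin oxidation would then give the saturated dialdehyde F2, which has no double bond left to migrate. Its SmI2 pinacol cyclisation, now with an equatorial methyl in the chair, should give the 8β-methyl diol 23 directly, and the route resumes at step 16.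

Step 18. The process at risk is leakage between boat and chair transition states, or incomplete Z-enolate formation, which would erode the configuration of the side-chain carbon (the transfer from C4 to C2 is stereospecific in any case). The fallback sets out from alcohol 25 and separates the two stereocentres. Acetylation (Ac2O, DMAP) gives the 4β-acetate F3; LDA and TMSCl give the silyl ketene acetal F4, which rearranges to the trimethylsilyl ester F5 and on aqueous work-up gives the C2 acetic acid F6. Pivaloyl chloride and Et3N give the mixed pivalic anhydride F7, which lithiated (S)-4-benzyl-1,3-oxazolidin-2-one converts into the N-acyl oxazolidinone F8. Evans methylation (NaHMDS, then iodomethane 2, −78 °C) under auxiliary control should give the α-methyl imide F9, and LiBH4 removes the auxiliary to give primary alcohol 30, where the route resumes at step 20.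

Step 7. The process at risk is slow insertion next to the quaternary carbon and insufficient discrimination between the two faces of the dienone against the modest methyl/silyloxymethyl bias, which would give diastereomers. The fallback sets out from dienone 7 and alkenylalane 10 (made in step 6 and used without borylation). Copper-catalysed asymmetric conjugate addition with a chiral N-heterocyclic carbene–copper catalyst (Cu(OTf)2, chiral NHC–silver complex, THF, −30 °C) would give the aluminium enolate F10, which on aqueous work-up gives enone 12, where the route resumes at step 8.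

Further compounds
F1 | step 14 | saturated diol (8-methyl set before ring closure) | OCC[C@@H](C)[C@H]1[C@H](CO)[C@H](O[Si](C)(C)C(C)(C)C)C=C[C@]1(C)CO[Si](c2ccccc2)(c2ccccc2)C(C)(C)C
F2 | step 14 | saturated dialdehyde | O=CC[C@@H](C)[C@H]1[C@H](C=O)[C@H](O[Si](C)(C)C(C)(C)C)C=C[C@]1(C)CO[Si](c2ccccc2)(c2ccccc2)C(C)(C)C
F3 | step 18 | 4β-acetate of 25 | C[C@@H]1C[C@@H](OC2(C)C)[C@@H](O2)[C@@H]3[C@H](OC(C)=O)C=C[C@](C)(CO[Si](c4ccccc4)(c4ccccc4)C(C)(C)C)[C@@H]13
F4 | step 18 | O-trimethylsilyl ketene acetal of F3 | C[C@@H]1C[C@@H](OC2(C)C)[C@@H](O2)[C@@H]3[C@H](OC(=C)O[Si](C)(C)C)C=C[C@](C)(CO[Si](c4ccccc4)(c4ccccc4)C(C)(C)C)[C@@H]13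
F5 | step 18 | trimethylsilyl (decalin-2β-yl)acetate | C[Si](C)(C)OC(=O)C[C@H]1C=C[C@H]2[C@H](OC3(C)C)[C@H](O3)C[C@@H](C)[C@@H]2[C@@]1(C)CO[Si](c4ccccc4)(c4ccccc4)C(C)(C)C
F6 | step 18 | (decalin-2β-yl)acetic acid | OC(=O)C[C@H]1C=C[C@H]2[C@H](OC3(C)C)[C@H](O3)C[C@@H](C)[C@@H]2[C@@]1(C)CO[Si](c4ccccc4)(c4ccccc4)C(C)(C)C
F7 | step 18 | mixed pivalic anhydride of F6 | CC(C)(C)C(=O)OC(=O)C[C@H]1C=C[C@H]2[C@H](OC3(C)C)[C@H](O3)C[C@@H](C)[C@@H]2[C@@]1(C)CO[Si](c4ccccc4)(c4ccccc4)C(C)(C)C
F8 | step 18 | N-acyl (S)-4-benzyl-1,3-oxazolidin-2-one of F6 | O=C1OC[C@H](Cc2ccccc2)N1C(=O)C[C@H]3C=C[C@H]4[C@H](OC5(C)C)[C@H](O5)C[C@@H](C)[C@@H]4[C@@]3(C)CO[Si](c6ccccc6)(c6ccccc6)C(C)(C)C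
F9 | step 18 | α-methylated imide | O=C1OC[C@H](Cc2ccccc2)N1C(=O)[C@@H](C)[C@H]3C=C[C@H]4[C@H](OC5(C)C)[C@H](O5)C[C@@H](C)[C@@H]4[C@@]3(C)CO[Si](c6ccccc6)(c6ccccc6)C(C)(C)C
F10 | step 7 | diisobutylaluminium dienolate of 12 | CC[Si](CC)(CC)OCCC(=C)[C@H]1C=C(O[Al](CC(C)C)CC(C)C)C=C[C@]1(C)CO[Si](c2ccccc2)(c2ccccc2)C(C)(C)C
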